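**Retrosynthetic overview**

- Numbering is that of germacrane: C6 = lactone O–CH, C7 = ring-fusion CH, C8 = acyloxy CH, C11–C13 = methylene-lactone carbons, C14/C15 = CH2OH carbons on C10/C4. Endgame: target ⇐ 14,15-bis-silyl ether ⇐ acylation at O-8 ⇐ 8-hydroxy lactone.
- Key disconnection: C6–C7, by an intramolecular chromium Barbier (Nozaki–Hiyama–Kishi) 2-(methoxycarbonyl)allylation of an acyclic (8R)-enal/(Z)-2-(bromomethyl)enoate. The ten-membered carbocycle closes first, the C6 alkoxide then closes the γ-lactone in the same flask, and C6 and C7 are set from C8.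
- Enabling feature: the α-methylene-γ-butyrolactone fused across C6–C7 (O–C6–C7–C11(=C13H2)–C12=O) is the retron of a carbonyl 2-(alkoxycarbonyl)allylation. The two ring-cis trisubstituted olefins C4=C5 and C1=C10 fold the chain for ten-membered closure, and the oxygenated C8 next to C7 relays its configuration.
- Precursor assembly: bromide unit by Baylis–Hillman reaction and allylic bromination at C7; C1=C10 by Horner–Wadsworth–Emmons olefination of glutaraldehyde with a (5R)-phosphono-lactone (from triethyl phosphonoacetate and an (R)-glycidyl ether, the only bought stereocentre); C4=C5 by cross-aldol condensation with glyoxal mono-acetal; one i-Bu2AlH reduction unveils O-8, O-14 and O-15.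

Key step: step 12

Remark: (R)-glycidyl 4-methoxybenzyl ether is taken as a purchasable material (otherwise one step from (S)-glycidol); the sense of 1,2-induction from C8 in the ring closure is assumed to follow the Felkin–Anh model given under step 12.

**Route**

Step 1
Reactants: 1 triethyl phosphonoacetate; 2 (R)-glycidyl 4-methoxybenzyl ether
Product: 4 (5R)-3-(diethoxyphosphoryl)-5-{[(4-methoxybenzyl)oxy]methyl}dihydrofuran-2(3H)-one (C3 epimers), via open-chain sodium alkoxide 3 (not isolated)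
Conditions: NaH, THF/toluene, 0 to 100 °C
Reagents that add atoms: none
Why: The sodium phosphonoacetate should open the epoxide at its CH2 terminus (SN2, the C8–O bond is untouched so the bought configuration is kept) and the alkoxide 3 should lactonise on the ethyl ester (5-exo-trig), the standard route to α-phosphono-γ-butyrolactones.

Step 2
Reactants: 4 phosphono-lactone; 5 glutaraldehyde
Product: 6 (5E)-5-[(5R)-5-{[(4-methoxybenzyl)oxy]methyl}-2-oxodihydrofuran-3(2H)-ylidene]pentanal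
Conditions: 5 (50% aq., 5 equiv), K2CO3, THF/H2O, 0 °C to rt
Reagents that add atoms: none
Why: Horner–Wadsworth–Emmons olefination with a large excess of the symmetrical dialdehyde should stop at mono-olefination and give mainly the E-alkylidene lactone (chain trans to the lactone carbonyl, hence C2 cis to C9), the usual outcome for α-phosphono lactones.

Step 3
Reactants: 6 aldehyde; 7 2,2-dimethoxyacetaldehyde
Product: 8 (2E)-4,4-dimethoxy-2-{(3E)-3-[(5R)-5-{[(4-methoxybenzyl)oxy]methyl}-2-oxodihydrofuran-3(2H)-ylidene]propyl}but-2-enal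
Conditions: 7 (60% aq., 3 equiv), pyrrolidine (20 mol%), PhCO2H (20 mol%), i-PrOH, 45 °C
Reagents that add atoms: none
Why: Amine-catalysed cross-aldol condensation (enamine of the only enolisable aldehyde, a non-enolisable and highly electrophilic acceptor, then dehydration) should give the 2-alkyl-2-enal, whose thermodynamically preferred E form has the acetal carbon cis to C3 as the C4=C5 olefin requires.

Step 4
Reactants: 8 enal lactone
Product: 9 (2R,4E,8E)-4,8-bis(hydroxymethyl)-10,10-dimethoxy-1-[(4-methoxybenzyl)oxy]deca-4,8-dien-2-ol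
Conditions: i-Bu2AlH (7 equiv), CH2Cl2, −78 to 0 °C; aq. potassium sodium tartrate
Reagents that add atoms: none
Why: Hydride reduction with i-Bu2AlH should reduce the enal by 1,2-addition and the alkylidene lactone through its lactol to the diol while the acetal, the PMB ether and the olefins are inert, so that O-14, O-15 and O-8 are unveiled in one operation.

Step 5
Reactants: 9 triol
Product: 10 (2R,4E,8E)-4,8-bis{[(tert-butyldiphenylsilyl)oxy]methyl}-10,10-dimethoxy-1-[(4-methoxybenzyl)oxy]deca-4,8-dien-2-ol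
Conditions: TBDPSCl (2.1 equiv), imidazole, CH2Cl2, 0 °C
Reagents that add atoms: tert-butyldiphenylsilyl chloride (TBDPSCl), CC(C)(C)[Si](Cl)(c1ccccc1)c1ccccc1
Why: Silylation with the bulky chlorosilane should be selective for the two primary allylic hydroxyls over the secondary C8 hydroxyl.

Step 6
Reactants: 10 secondary alcohol
Product: 11 (2R,4E,8E)-2-[(tert-butyldimethylsilyl)oxy]-4,8-bis{[(tert-butyldiphenylsilyl)oxy]methyl}-10,10-dimethoxy-1-[(4-methoxybenzyl)oxy]deca-4,8-diene
Conditions: TBSCl, imidazole, DMAP (cat.), DMF, 40 °C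
Reagents that add atoms: tert-butyldimethylsilyl chloride (TBSCl), CC(C)(C)[Si](C)(C)Cl
Why: Imidazole-promoted silylation of the remaining secondary alcohol avoids silyl triflates and therefore should leave the allylic dimethyl acetal intact.

Step 7
Reactants: 11 PMB ether
Product: 12 (2R,4E,8E)-2-[(tert-butyldimethylsilyl)oxy]-4,8-bis{[(tert-butyldiphenylsilyl)oxy]methyl}-10,10-dimethoxydeca-4,8-dien-1-ol
Conditions: DDQ, CH2Cl2/pH 7 buffer, 0 °C
Reagents that add atoms: none
Why: Oxidative PMB cleavage by DDQ (benzylic hydride abstraction, hydrolysis of the oxocarbenium ion) under buffered conditions should spare the silyl ethers and the acetal.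

Step 8
Reactants: 12 primary alcohol
Product: 13 (2R,4E,8E)-2-[(tert-butyldimethylsilyl)oxy]-4,8-bis{[(tert-butyldiphenylsilyl)oxy]methyl}-10,10-dimethoxydeca-4,8-dienal
Conditions: Dess–Martin periodinane, pyridine, CH2Cl2, 0 °C to rt
Reagents that add atoms: none
Why: Dess–Martin oxidation under buffered, non-epimerising conditions should give the α-silyloxy aldehyde with C8 unchanged.

Step 9
Reactants: 13 aldehyde; 14 methyl acrylate
Product: 15 methyl (4R,6E,10E)-4-[(tert-butyldimethylsilyl)oxy]-6,10-bis{[(tert-butyldiphenylsilyl)oxy]methyl}-3-hydroxy-12,12-dimethoxy-2-methylidenedodeca-6,10-dienoate (C3 epimers)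
Conditions: DABCO (1 equiv), neat in 14, rt
Reagents that add atoms: none
Why: In this Morita–Baylis–Hillman reaction the DABCO–acrylate zwitterion should add to the activated α-silyloxy aldehyde, and the new C7 carbinol centre may form as a mixture because C7 becomes sp2 in the next step.

Step 10
Reactants: 15 Baylis–Hillman adduct
Product: 16 methyl (2Z,4R,6E,10E)-2-(bromomethyl)-4-[(tert-butyldimethylsilyl)oxy]-6,10-bis{[(tert-butyldiphenylsilyl)oxy]methyl}-12,12-dimethoxydodeca-2,6,10-trienoate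
Conditions: NBS, Me2S, CH2Cl2, 0 °C to rt
Reagents that add atoms: N-bromosuccinimide (NBS), BrN1C(=O)CCC1=O
Why: Corey–Kim-type activation of the allylic alcohol as its alkoxysulfonium salt and SN2′ delivery of bromide should give the rearranged conjugated (Z)-2-(bromomethyl)alk-2-enoate, the standard transposition of Baylis–Hillman adducts.

Step 11
Reactants: 16 acetal bromide
Product: 17 methyl (2Z,4R,6E,10E)-2-(bromomethyl)-4-[(tert-butyldimethylsilyl)oxy]-6,10-bis{[(tert-butyldiphenylsilyl)oxy]methyl}-12-oxododeca-2,6,10-trienoate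
Conditions: PPTS (cat.), acetone/H2O, rt
Reagents that add atoms: water, O
Why: Mild acid-catalysed acetal hydrolysis, fast for an allylic acetal through its conjugated oxocarbenium ion, should unmask the enal while the silyl ethers and the allylic bromide survive.

Step 12
Reactants: 17 enal allylic bromide
Product: 20 (1(10)E,4E,6R,7S,8R)-8-[(tert-butyldimethylsilyl)oxy]-14,15-bis[(tert-butyldiphenylsilyl)oxy]germacra-1(10),4,11(13)-trien-12,6-olide, via allylchromium dichloride 18 (not isolated), via ring-closed hydroxy ester 19 (not isolated)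
Conditions: CrCl2 (8 equiv), THF, 0.003 M, slow addition of 17, rt; then aq. NH4Cl
Reagents that add atoms: none
Why: CrCl2 (two equivalents of divalent chromium per C–Br bond) should convert the allylic bromide into the σ-allyl trivalent-chromium species 18, whose E and Z forms interconvert, and this adds through its γ-carbon C7 to the enal carbonyl C6 in a six-membered chair (Zimmerman–Traxler) transition state that moves the double bond to C11=C13, after which the chromium alkoxide of 19 acylates on the neighbouring methyl ester to give the γ-lactone. The closest known reaction type is the chromium-mediated intramolecular Barbier (Nozaki–Hiyama–Kishi) 2-(alkoxycarbonyl)allylation of ω-formyl 2-(bromomethyl)alk-2-enoates, which is established for closing ten-membered sesquiterpene lactone rings at this same bond. The carbocycle closes by a 10-exo-trig addition to the C6=O group with allyl transposition (SE2′), and the lactone by a 5-exo-trig acyl substitution. C6 is set by the chair in which C5 and C8 are both pseudo-equatorial (reaction through the E-allylchromium form), which gives the anti adduct and hence the trans-fused lactone. C7 is set by the C8 stereocentre: C8–H points toward C5 (no syn-pentane contact), the bulky OTBS group lies anti to the forming bond (the Felkin–Anh sense known for γ-alkoxy allylchromium reagents) and the C9 chain closes the ring from the remaining position, so that 8R should give the H-7/H-8 cis relationship of the target. The step needs γ- over α-attack, 1,2- over 1,4-addition and cyclisation over oligomerisation, which should be secured by the chair transition state, by the oxophilic chromium, and by high dilution together with the two ring-cis trisubstituted olefins that fold the chain, while the poor silyloxy leaving group suppresses 1,4-elimination of the allylmetal.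

Step 13
Reactants: 20 silylated lactone
Product: 21 (1(10)E,4E,6R,7R,8R)-14,15-bis[(tert-butyldiphenylsilyl)oxy]-8-hydroxygermacra-1(10),4,11(13)-trien-12,6-olide
Conditions: CSA (cat.), MeOH/CH2Cl2, 0 °C to rt
Reagents that add atoms: none
Why: Acid-catalysed methanolysis should remove the secondary TBS ether much faster than the two primary TBDPS ethers (selective desilylation), and the γ-lactone is stable to these conditions.

Step 14
Reactants: 21 C8 alcohol; 22 3-methylbutanoic anhydride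
Product: 23 (1(10)E,4E,6R,7R,8R)-14,15-bis[(tert-butyldiphenylsilyl)oxy]-8-(3-methylbutanoyloxy)germacra-1(10),4,11(13)-trien-12,6-olide
Conditions: DMAP (cat.), pyridine, CH2Cl2, rt
Reagents that add atoms: none
Why: DMAP-catalysed acylation of the only free hydroxyl should install the 3-methylbutanoate with retention at C8.

Step 15
Reactants: 23 bis-silyl ether
Product: 24 (3aR,4R,6E,10E,11aR)-6,10-bis(hydroxymethyl)-3-methylidene-2-oxo-2,3,3a,4,5,8,9,11a-octahydrocyclodeca[b]furan-4-yl 3-methylbutanoate (target)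
Conditions: HF·pyridine, pyridine/THF, 0 °C to rt
Reagents that add atoms: none
Why: Fluoride-mediated cleavage of the two primary TBDPS ethers with buffered HF·pyridine, conditions that tolerate the α-methylene lactone and the ester, should release the target.

**Compound list**

1 | triethyl phosphonoacetate | CCOC(=O)CP(=O)(OCC)OCC | starting material
2 | (R)-glycidyl 4-methoxybenzyl ether, (2R)-2-{[(4-methoxybenzyl)oxy]methyl}oxirane | COc1ccc(COC[C@H]2CO2)cc1 | starting material
3 | ethyl (4R)-2-(diethoxyphosphoryl)-4-hydroxy-5-[(4-methoxybenzyl)oxy]pentanoate (C2 epimers, present as sodium alkoxide) | CCOC(=O)C(C[C@@H](O)COCc1ccc(OC)cc1)P(=O)(OCC)OCC | intermediate (not isolated)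
4 | (5R)-3-(diethoxyphosphoryl)-5-{[(4-methoxybenzyl)oxy]methyl}dihydrofuran-2(3H)-one (C3 epimers) | CCOP(=O)(OCC)C1C[C@H](COCc2ccc(OC)cc2)OC1=O | intermediate
5 | glutaraldehyde (pentanedial) | O=CCCCC=O | starting material
6 | (5E)-5-[(5R)-5-{[(4-methoxybenzyl)oxy]methyl}-2-oxodihydrofuran-3(2H)-ylidene]pentanal | O=CCCC/C=C1\C[C@H](COCc2ccc(OC)cc2)OC1=O | intermediate
7 | 2,2-dimethoxyacetaldehyde | COC(OC)C=O | starting material
8 | (2E)-4,4-dimethoxy-2-{(3E)-3-[(5R)-5-{[(4-methoxybenzyl)oxy]methyl}-2-oxodihydrofuran-3(2H)-ylidene]propyl}but-2-enal | COC(OC)/C=C(/C=O)CC/C=C1\C[C@H](COCc2ccc(OC)cc2)OC1=O | intermediate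
9 | (2R,4E,8E)-4,8-bis(hydroxymethyl)-10,10-dimethoxy-1-[(4-methoxybenzyl)oxy]deca-4,8-dien-2-ol | COC(OC)/C=C(/CO)CC/C=C(/CO)C[C@@H](O)COCc1ccc(OC)cc1 | intermediate
10 | (2R,4E,8E)-4,8-bis{[(tert-butyldiphenylsilyl)oxy]methyl}-10,10-dimethoxy-1-[(4-methoxybenzyl)oxy]deca-4,8-dien-2-ol | COC(OC)/C=C(/CO[Si](c1ccccc1)(c1ccccc1)C(C)(C)C)CC/C=C(/CO[Si](c1ccccc1)(c1ccccc1)C(C)(C)C)C[C@@H](O)COCc1ccc(OC)cc1 | intermediate
11 | (2R,4E,8E)-2-[(tert-butyldimethylsilyl)oxy]-4,8-bis{[(tert-butyldiphenylsilyl)oxy]methyl}-10,10-dimethoxy-1-[(4-methoxybenzyl)oxy]deca-4,8-diene | COC(OC)/C=C(/CO[Si](c1ccccc1)(c1ccccc1)C(C)(C)C)CC/C=C(/CO[Si](c1ccccc1)(c1ccccc1)C(C)(C)C)C[C@@H](O[Si](C)(C)C(C)(C)C)COCc1ccc(OC)cc1 | intermediate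
12 | (2R,4E,8E)-2-[(tert-butyldimethylsilyl)oxy]-4,8-bis{[(tert-butyldiphenylsilyl)oxy]methyl}-10,10-dimethoxydeca-4,8-dien-1-ol | COC(OC)/C=C(/CO[Si](c1ccccc1)(c1ccccc1)C(C)(C)C)CC/C=C(/CO[Si](c1ccccc1)(c1ccccc1)C(C)(C)C)C[C@@H](O[Si](C)(C)C(C)(C)C)CO | intermediate
13 | (2R,4E,8E)-2-[(tert-butyldimethylsilyl)oxy]-4,8-bis{[(tert-butyldiphenylsilyl)oxy]methyl}-10,10-dimethoxydeca-4,8-dienal | COC(OC)/C=C(/CO[Si](c1ccccc1)(c1ccccc1)C(C)(C)C)CC/C=C(/CO[Si](c1ccccc1)(c1ccccc1)C(C)(C)C)C[C@@H](O[Si](C)(C)C(C)(C)C)C=O | intermediate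
14 | methyl acrylate | C=CC(=O)OC | starting material
15 | methyl (4R,6E,10E)-4-[(tert-butyldimethylsilyl)oxy]-6,10-bis{[(tert-butyldiphenylsilyl)oxy]methyl}-3-hydroxy-12,12-dimethoxy-2-methylidenedodeca-6,10-dienoate (C3 epimers) | COC(OC)/C=C(/CO[Si](c1ccccc1)(c1ccccc1)C(C)(C)C)CC/C=C(/CO[Si](c1ccccc1)(c1ccccc1)C(C)(C)C)C[C@@H](O[Si](C)(C)C(C)(C)C)C(O)C(=C)C(=O)OC | intermediate
16 | methyl (2Z,4R,6E,10E)-2-(bromomethyl)-4-[(tert-butyldimethylsilyl)oxy]-6,10-bis{[(tert-butyldiphenylsilyl)oxy]methyl}-12,12-dimethoxydodeca-2,6,10-trienoate | COC(OC)/C=C(/CO[Si](c1ccccc1)(c1ccccc1)C(C)(C)C)CC/C=C(/CO[Si](c1ccccc1)(c1ccccc1)C(C)(C)C)C[C@@H](O[Si](C)(C)C(C)(C)C)/C=C(\CBr)C(=O)OC | intermediate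
17 | methyl (2Z,4R,6E,10E)-2-(bromomethyl)-4-[(tert-butyldimethylsilyl)oxy]-6,10-bis{[(tert-butyldiphenylsilyl)oxy]methyl}-12-oxododeca-2,6,10-trienoate | O=C/C=C(/CO[Si](c1ccccc1)(c1ccccc1)C(C)(C)C)CC/C=C(/CO[Si](c1ccccc1)(c1ccccc1)C(C)(C)C)C[C@@H](O[Si](C)(C)C(C)(C)C)/C=C(\CBr)C(=O)OC | intermediate
18 | allylchromium dichloride from 17 (trivalent chromium on C13, E/Z forms interconverting, 8R) | O=C/C=C(/CO[Si](c1ccccc1)(c1ccccc1)C(C)(C)C)CC/C=C(/CO[Si](c1ccccc1)(c1ccccc1)C(C)(C)C)C[C@@H](O[Si](C)(C)C(C)(C)C)C=C(C[Cr](Cl)Cl)C(=O)OC | intermediate (not isolated)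
19 | methyl (1(10)E,4E,6R,7S,8R)-8-[(tert-butyldimethylsilyl)oxy]-14,15-bis[(tert-butyldiphenylsilyl)oxy]-6-hydroxygermacra-1(10),4,11(13)-trien-12-oate (present as its trivalent-chromium alkoxide) | C=C(C(=O)OC)[C@H]1[C@H](O)/C=C(/CO[Si](c2ccccc2)(c2ccccc2)C(C)(C)C)CC/C=C(/CO[Si](c2ccccc2)(c2ccccc2)C(C)(C)C)C[C@H]1O[Si](C)(C)C(C)(C)C | intermediate (not isolated)
20 | (1(10)E,4E,6R,7S,8R)-8-[(tert-butyldimethylsilyl)oxy]-14,15-bis[(tert-butyldiphenylsilyl)oxy]germacra-1(10),4,11(13)-trien-12,6-olide (spatial arrangement of the target; the C7 descriptor is S only because of the silyl group on O-8) | C=C1C(=O)O[C@@H]2/C=C(/CO[Si](c3ccccc3)(c3ccccc3)C(C)(C)C)CC/C=C(/CO[Si](c3ccccc3)(c3ccccc3)C(C)(C)C)C[C@@H](O[Si](C)(C)C(C)(C)C)[C@@H]12 | intermediate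
21 | (1(10)E,4E,6R,7R,8R)-14,15-bis[(tert-butyldiphenylsilyl)oxy]-8-hydroxygermacra-1(10),4,11(13)-trien-12,6-olide | C=C1C(=O)O[C@@H]2/C=C(/CO[Si](c3ccccc3)(c3ccccc3)C(C)(C)C)CC/C=C(/CO[Si](c3ccccc3)(c3ccccc3)C(C)(C)C)C[C@@H](O)[C@@H]12 | intermediate
22 | 3-methylbutanoic (isovaleric) anhydride | CC(C)CC(=O)OC(=O)CC(C)C | starting material
23 | (1(10)E,4E,6R,7R,8R)-14,15-bis[(tert-butyldiphenylsilyl)oxy]-8-(3-methylbutanoyloxy)germacra-1(10),4,11(13)-trien-12,6-olide | C=C1C(=O)O[C@@H]2/C=C(/CO[Si](c3ccccc3)(c3ccccc3)C(C)(C)C)CC/C=C(/CO[Si](c3ccccc3)(c3ccccc3)C(C)(C)C)C[C@@H](OC(=O)CC(C)C)[C@@H]12 | intermediate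
24 | (3aR,4R,6E,10E,11aR)-6,10-bis(hydroxymethyl)-3-methylidene-2-oxo-2,3,3a,4,5,8,9,11a-octahydrocyclodeca[b]furan-4-yl 3-methylbutanoate | C=C1C(=O)O[C@@H]2/C=C(/CO)CC/C=C(/CO)C[C@@H](OC(=O)CC(C)C)[C@@H]12 | target

**Step count and risks**

Total step count: 15. Longest linear sequence: 15 steps (from 1 and 2 to 24).

Steps most likely to fail:

1. Step 12 (key step). The aldehyde may attack the other face of the allyl unit relative to the C8 silyloxy group (C9 chain anti, oxygen inside). That would give the trans-lactone with C6 and C7 both wrong relative to C8. Fallback (sets out from 10, comes back at 23): C8 is inverted before the sequence and once more when the ester is introduced. Mitsunobu reaction of 10 (4-nitrobenzoic acid, PPh3, DIAD) should give the inverted (2S)-4-nitrobenzoate F1, and methanolysis (K2CO3, MeOH) the (2S)-alcohol F2. The operations of steps 6 to 11 applied to F2 should give in turn the TBS ether F3, the primary alcohol F4, the α-silyloxy aldehyde F5, the Baylis–Hillman adduct F6, the (Z)-allylic bromide F7 and the enal F8. CrCl2 ring closure of F8, through the allylchromium dichloride F9 and the ring-closed hydroxy ester F10 (neither isolated), would then give the (6R,7S,8S)-lactone F11, which has the C6/C7 arrangement of the target, and acid methanolysis would give the 8-epi alcohol F12. Mitsunobu esterification of F12 with 3-methylbutanoic acid (PPh3, DIAD) inverts C8 while it installs the ester and returns to 23.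

2. Step 3. Aldehyde 6 may self-condense, the amine catalyst may add reversibly to the alkylidene lactone, and dehydration may be incomplete (one step earlier, glutaraldehyde may also be olefinated twice). Fallback (sets out from 4 and 7, comes back at 9): the C4=C5 olefin is made first by a stabilised Wittig reaction. C-Allylation of methyl (triphenylphosphoranylidene)acetate with allyl bromide should give the ylide methyl 2-(triphenylphosphoranylidene)pent-4-enoate F13, and its Wittig reaction with 7 the E-enoate methyl (2E)-4,4-dimethoxy-2-(prop-2-en-1-yl)but-2-enoate F14. Hydroboration of the terminal olefin (9-BBN, then NaBO3) would give the primary alcohol F15, and Dess–Martin oxidation the aldehyde F16. Horner–Wadsworth–Emmons reaction of F16 with 4 (LiCl, DBU) should give the E-alkylidene lactone ester F17, and i-Bu2AlH reduction of its ester and lactone groups returns to triol 9.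

3. Step 9. The addition is slow, and during it the amine may epimerise the α-silyloxy aldehyde at C8 or promote 1,2-silyl migration in the adduct. Fallback (sets out from 13, comes back at 15): vinylalumination in place of amine catalysis. Hydroalumination of methyl propiolate (i-Bu2AlH, N-methylmorpholine N-oxide, THF, 0 °C) should give [1-(methoxycarbonyl)ethenyl]bis(2-methylpropyl)aluminium F18, which adds to 13 at low temperature without base to give 15 directly.

Further compounds
F1 | step 12 | (2S,4E,8E)-4,8-bis{[(tert-butyldiphenylsilyl)oxy]methyl}-10,10-dimethoxy-1-[(4-methoxybenzyl)oxy]deca-4,8-dien-2-yl 4-nitrobenzoate | COC(OC)/C=C(/CO[Si](c1ccccc1)(c1ccccc1)C(C)(C)C)CC/C=C(/CO[Si](c1ccccc1)(c1ccccc1)C(C)(C)C)C[C@H](OC(=O)c1ccc(cc1)[N+](=O)[O-])COCc1ccc(OC)cc1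
F2 | step 12 | (2S,4E,8E)-4,8-bis{[(tert-butyldiphenylsilyl)oxy]methyl}-10,10-dimethoxy-1-[(4-methoxybenzyl)oxy]deca-4,8-dien-2-ol | COC(OC)/C=C(/CO[Si](c1ccccc1)(c1ccccc1)C(C)(C)C)CC/C=C(/CO[Si](c1ccccc1)(c1ccccc1)C(C)(C)C)C[C@H](O)COCc1ccc(OC)cc1
F3 | step 12 | (2S,4E,8E)-2-[(tert-butyldimethylsilyl)oxy]-4,8-bis{[(tert-butyldiphenylsilyl)oxy]methyl}-10,10-dimethoxy-1-[(4-methoxybenzyl)oxy]deca-4,8-diene | COC(OC)/C=C(/CO[Si](c1ccccc1)(c1ccccc1)C(C)(C)C)CC/C=C(/CO[Si](c1ccccc1)(c1ccccc1)C(C)(C)C)C[C@H](O[Si](C)(C)C(C)(C)C)COCc1ccc(OC)cc1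
F4 | step 12 | (2S,4E,8E)-2-[(tert-butyldimethylsilyl)oxy]-4,8-bis{[(tert-butyldiphenylsilyl)oxy]methyl}-10,10-dimethoxydeca-4,8-dien-1-ol | COC(OC)/C=C(/CO[Si](c1ccccc1)(c1ccccc1)C(C)(C)C)CC/C=C(/CO[Si](c1ccccc1)(c1ccccc1)C(C)(C)C)C[C@H](O[Si](C)(C)C(C)(C)C)CO
F5 | step 12 | (2S,4E,8E)-2-[(tert-butyldimethylsilyl)oxy]-4,8-bis{[(tert-butyldiphenylsilyl)oxy]methyl}-10,10-dimethoxydeca-4,8-dienal | COC(OC)/C=C(/CO[Si](c1ccccc1)(c1ccccc1)C(C)(C)C)CC/C=C(/CO[Si](c1ccccc1)(c1ccccc1)C(C)(C)C)C[C@H](O[Si](C)(C)C(C)(C)C)C=O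
F6 | step 12 | methyl (4S,6E,10E)-4-[(tert-butyldimethylsilyl)oxy]-6,10-bis{[(tert-butyldiphenylsilyl)oxy]methyl}-3-hydroxy-12,12-dimethoxy-2-methylidenedodeca-6,10-dienoate (C3 epimers) | COC(OC)/C=C(/CO[Si](c1ccccc1)(c1ccccc1)C(C)(C)C)CC/C=C(/CO[Si](c1ccccc1)(c1ccccc1)C(C)(C)C)C[C@H](O[Si](C)(C)C(C)(C)C)C(O)C(=C)C(=O)OC
F7 | step 12 | methyl (2Z,4S,6E,10E)-2-(bromomethyl)-4-[(tert-butyldimethylsilyl)oxy]-6,10-bis{[(tert-butyldiphenylsilyl)oxy]methyl}-12,12-dimethoxydodeca-2,6,10-trienoate | COC(OC)/C=C(/CO[Si](c1ccccc1)(c1ccccc1)C(C)(C)C)CC/C=C(/CO[Si](c1ccccc1)(c1ccccc1)C(C)(C)C)C[C@H](O[Si](C)(C)C(C)(C)C)/C=C(\CBr)C(=O)OC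
F8 | step 12 | methyl (2Z,4S,6E,10E)-2-(bromomethyl)-4-[(tert-butyldimethylsilyl)oxy]-6,10-bis{[(tert-butyldiphenylsilyl)oxy]methyl}-12-oxododeca-2,6,10-trienoate | O=C/C=C(/CO[Si](c1ccccc1)(c1ccccc1)C(C)(C)C)CC/C=C(/CO[Si](c1ccccc1)(c1ccccc1)C(C)(C)C)C[C@H](O[Si](C)(C)C(C)(C)C)/C=C(\CBr)C(=O)OC
F9 | step 12 | allylchromium dichloride from F8 (trivalent chromium on C13, 8S, not isolated) | O=C/C=C(/CO[Si](c1ccccc1)(c1ccccc1)C(C)(C)C)CC/C=C(/CO[Si](c1ccccc1)(c1ccccc1)C(C)(C)C)C[C@H](O[Si](C)(C)C(C)(C)C)C=C(C[Cr](Cl)Cl)C(=O)OC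
F10 | step 12 | methyl (1(10)E,4E,6R,7S,8S)-8-[(tert-butyldimethylsilyl)oxy]-14,15-bis[(tert-butyldiphenylsilyl)oxy]-6-hydroxygermacra-1(10),4,11(13)-trien-12-oate (as chromium alkoxide, not isolated) | C=C(C(=O)OC)[C@H]1[C@H](O)/C=C(/CO[Si](c2ccccc2)(c2ccccc2)C(C)(C)C)CC/C=C(/CO[Si](c2ccccc2)(c2ccccc2)C(C)(C)C)C[C@@H]1O[Si](C)(C)C(C)(C)C
F11 | step 12 | (1(10)E,4E,6R,7S,8S)-8-[(tert-butyldimethylsilyl)oxy]-14,15-bis[(tert-butyldiphenylsilyl)oxy]germacra-1(10),4,11(13)-trien-12,6-olide | C=C1C(=O)O[C@@H]2/C=C(/CO[Si](c3ccccc3)(c3ccccc3)C(C)(C)C)CC/C=C(/CO[Si](c3ccccc3)(c3ccccc3)C(C)(C)C)C[C@H](O[Si](C)(C)C(C)(C)C)[C@@H]12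
F12 | step 12 | (1(10)E,4E,6R,7R,8S)-14,15-bis[(tert-butyldiphenylsilyl)oxy]-8-hydroxygermacra-1(10),4,11(13)-trien-12,6-olide | C=C1C(=O)O[C@@H]2/C=C(/CO[Si](c3ccccc3)(c3ccccc3)C(C)(C)C)CC/C=C(/CO[Si](c3ccccc3)(c3ccccc3)C(C)(C)C)C[C@H](O)[C@@H]12
F13 | step 3 | methyl 2-(triphenylphosphoranylidene)pent-4-enoate | C=CCC(C(=O)OC)=P(c1ccccc1)(c1ccccc1)c1ccccc1
F14 | step 3 | methyl (2E)-4,4-dimethoxy-2-(prop-2-en-1-yl)but-2-enoate | COC(OC)/C=C(/C(=O)OC)CC=C
F15 | step 3 | methyl (2E)-2-(3-hydroxypropyl)-4,4-dimethoxybut-2-enoate | COC(OC)/C=C(/C(=O)OC)CCCO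
F16 | step 3 | methyl (2E)-4,4-dimethoxy-2-(3-oxopropyl)but-2-enoate | COC(OC)/C=C(/C(=O)OC)CCC=O
F17 | step 3 | methyl (2E)-4,4-dimethoxy-2-{(3E)-3-[(5R)-5-{[(4-methoxybenzyl)oxy]methyl}-2-oxodihydrofuran-3(2H)-ylidene]propyl}but-2-enoate | COC(OC)/C=C(/C(=O)OC)CC/C=C1\C[C@H](COCc2ccc(OC)cc2)OC1=O
F18 | step 9 | [1-(methoxycarbonyl)ethenyl]bis(2-methylpropyl)aluminium | C=C([Al](CC(C)C)CC(C)C)C(=O)OC
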